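## Structural features

The target (12) consists of two (2S)-7-hydroxy-5-methoxyflavan units, each a phloroglucinol-type benzene ring fused to a dihydropyran that carries a phenyl group at C2. One methylene carbon joins C8 of unit A to C6 of unit B, so two almost identical halves are linked through different ring positions, each ortho to a 7-hydroxyl. The only stereocentres are the two C2 carbons. They are remote from each other, both (S), next to no other stereocentre, and have no neighbouring function (no 3-hydroxyl, no 4-oxo group) that could relay or correct configuration. Fragile points are the benzylic C2–O1 ether bonds (acid ionisation, hydrogenolysis), the electron-rich free phenols (over-substitution, oxidation) and the diarylmethane link between two activated rings (acid-mediated scrambling). The real difficulties are absolute control at an isolated C2 centre and the unsymmetrical 8→6' junction. The key step exploits the O1–C2(Ph)–C3–C4 chain of each pyran fused at C4a/C8a. Read backwards, this is the [4+2] adduct of styrene with an ortho-quinone methide whose carbonyl is C8a=O and whose exocyclic methylene on C4a becomes C4. Since both halves contain the same flavan, one enantioselective cycloaddition can supply both stereocentres.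

## Logic of the disconnections

12 ⇒ 11. The C8–H bond of unit B is traced back to a C8–Br bond. The bromine is a removable blocking group that leaves C6 as the only open ring position of that half. The forward step must remove bromine without cleaving either benzylic C2–O1 bond.

11 ⇒ 9 + 8 (through 10). The bridge is cut at the CH2–C6 bond of unit B. This splits the molecule into two derivatives of one flavan: an electrophile, 10, released from 9, and a nucleophile, 8. The forward step needs C-alkylation of 8 at C6 and must outrun self-condensation of 10 with 9.

9 ⇒ 7 and 8 ⇒ 7. The C8–CH2 bond of 9 and the C8–Br bond of 8 are both cut back to the same phenol. The gain is that one intermediate serves both halves. The demand is C8 rather than C6 selectivity in two electrophilic substitutions; C8 is flanked only by the hydroxyl and the tied-back ring oxygen, whereas C6 is shielded by the 5-methoxy group.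

7 ⇒ 6. The O–acyl bond is restored. The acyl group is needed only for the two steps before and the cycloaddition itself, and comes off under conditions harmless to the C2–O1 bond.

6 ⇒ 3 + 4 (through 5). The O1–C2 and C3–C4 bonds are cut together. This removes the pyran ring, two skeletal bonds and the stereocentre in one operation and leaves an achiral benzyl alcohol and an achiral alkene. The forward step needs a chiral acid that selects one face of 4, and cycloaddition must be faster than arylation of 5 by the electron-rich rings present.

3 ⇒ 2 ⇒ 1. The benzylic alcohol is taken back to the aldehyde and the ester to the free 4-hydroxyl, which leads to a commercial aldehyde. The demands are acylation of the non-chelated hydroxyl only and a reduction that stops at the labile benzyl alcohol.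

## Other disconnections considered

Alternative 1: The cut removes three bonds of the unit A benzene ring (C7–C8, C8a–C4a, C6–C7). The precursor is the cyclobutenone A2, whose side chain carries the (S)-configured benzylic alkynyl ether; the alkyne terminus bears the bridge carbon and the finished unit B as its silyl ether. In the forward key step, heat or light would open A2 to a vinylketene, which adds the tethered alkynyl ether in a [2+2] fashion; ring opening and 6π closure would then give A1, and fluoride would release 12.
- In its favour: the substitution pattern of unit A is fixed by connectivity, so no site selectivity and no blocking group are needed on that half, and the unit A phenol emerges free. On this point it is better than the chosen plan, which relies on a C8 preference.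
- Against it: the step creates no stereocentre. Both C2 centres must exist beforehand, and unit B must still be made enantiopure and functionalised at C6 by other means. Secondary benzylic alkynyl ethers are prone to retro-ene loss of a ketene and to sigmatropic shifts at the temperatures a benzannulation needs. A2 itself is a long preparation.
- Comparison: mechanistically it is a catalyst-free pericyclic cascade of a known reaction type, which is an advantage over a key step without direct precedent. Structurally it solves only half of the regiochemical problem and none of the stereochemical one. In step economy it should be far longer than the chosen plan, which makes both halves from one three-step sequence.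

Alternative 2: The cut is at both C2–phenyl bonds. The precursors are the bis(chromene acetal) A4, used as a mixture of acetal stereoisomers, and phenylboronic acid A5. In the forward key step, Ni(cod)2 with a chiral TADDOL-derived phosphonite would ionise each acetal to a nickel-bound benzopyrylium unit and transfer phenyl twice to give A3. Hydrogenation of both C3=C4 bonds and desilylation would then give 12.
- In its favour: the reaction class is established on simple chromene acetals, which makes it better than the chosen key step in precedent. It is enantioconvergent and catalyst-controlled. The bridge and its 8,6' regiochemistry would be settled on achiral material. Two inductions in one molecule should raise the enantiomeric purity of the (S,S) isomer.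
- Against it: any imperfection at either site appears as the (S,R) diastereomer, which would be hard to separate. The 5,7-dioxygenated, 8-substituted acetals are much more electron-rich and hindered than the proven substrates. The 2-aryl-2H-chromene products can lose C2 configuration by reversible 6π ring opening. The final hydrogenation runs beside an allylic and benzylic C–O bond, which is more exposed than any bond in the chosen plan. No ring is closed, so both pyrans must be built conventionally.
- Comparison: structurally more convergent at the bridge, mechanistically better founded, but with a longer route to A4 and a more delicate endgame. Overall step count is expected to exceed that of the chosen plan.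

Alternative 3: The cut is at the C4–C4a bond of unit A. The precursor is the aryl ether A7, a phenol whose neighbouring oxygen carries the (S)-3-iodo-1-phenylpropyl chain. In the forward key step, a carbonate base (Cs2CO3) at high dilution would form the phenoxide, which attacks the primary iodide through its para carbon C4a; tautomerisation would give A6, and debenzylation would give 12.
- In its favour: the stereocentre would come from an enantiopure halohydrin building block by etherification with inversion, so no new asymmetric catalysis is needed. In certainty of absolute configuration it is equal to or better than the chosen plan. The resorcinol core of A7 is symmetric about its C5–C8 axis before etherification, so the 8-linkage of unit A needs no site selectivity, which is again better than the chosen plan.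
- Against it: phenoxides prefer O-alkylation. Intramolecular O-alkylation is geometrically excluded here, but intermolecular O-alkylation and elimination of HI remain. The carbon nucleophile must reach a chain anchored on the adjacent oxygen. Etherification of a doubly ortho-substituted phenol with a secondary benzylic alcohol is slow and can erode configuration through ionisation. Only the unit A pyran is closed, so unit B needs its own asymmetric synthesis and its own C6 functionalisation.
- Comparison: the ring closure is ordinary ionic chemistry and lower in risk than the chosen key step. It requires two different syntheses for two nearly identical halves, so it is clearly longer.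

Key step: step 3

Remark on the structures: the target, the benzyl alcohol skeleton and the cycloadduct skeleton are mutually consistent (both centres (S); unit A joined through C8, unit B through C6); no correction is needed.

Remark on the precursor design: the 4-oxygen carries a pivalate (3, 6) instead of an ether. This makes the rings of 3 and 6 less nucleophilic and methide 5 more electrophilic, makes 3 easier to handle, and allows unmasking by methanolysis instead of hydrogenolysis next to the C2–O1 bond.

Assumption: 1 is taken as commercially available. The sense of induction of the confined acid cannot be predicted for an unsubstituted methide, so the antipode that gives (2S) is to be found in a test reaction.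

## Route

Step 1
Reactants: 1 2,4-dihydroxy-6-methoxybenzaldehyde
Product: 2 4-formyl-3-hydroxy-5-methoxyphenyl 2,2-dimethylpropanoate
Conditions: PivCl (1.05 equiv), Et3N (1.1 equiv), CH2Cl2, −20 to 0 °C
Reagents that add atoms: pivaloyl chloride, CC(C)(C)C(Cl)=O
Why: Selective O-acylation; the 2-hydroxyl is held in a hydrogen bond to the formyl group, so the more acidic, non-chelated 4-hydroxyl should react first.

Step 2
Reactants: 2 4-formyl-3-hydroxy-5-methoxyphenyl 2,2-dimethylpropanoate
Product: 3 3-hydroxy-4-(hydroxymethyl)-5-methoxyphenyl 2,2-dimethylpropanoate
Conditions: NaBH4 (1.0 equiv), THF/MeOH, −10 °C, 15 min; pH 7 buffer; used crude at once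
Reagents that add atoms: none
Why: Borohydride reduction of the aldehyde; the hindered aryl pivalate should survive the short cold exposure, and the acyloxy group makes the salicyl alcohol less prone to over-reduction and self-condensation than an alkoxy analogue.

Step 3
Reactants: 3 3-hydroxy-4-(hydroxymethyl)-5-methoxyphenyl 2,2-dimethylpropanoate; 4 styrene
Product: 6 (2S)-5-methoxy-2-phenyl-3,4-dihydro-2H-chromen-7-yl 2,2-dimethylpropanoate, via ortho-quinone methide 5 (not isolated)
Conditions: IDPi (BINOL-derived imidodiphosphorimidate with 3,3'-aryl groups and N-triflyl groups, 5 mol %, the enantiomer that gives the (2S) product), styrene (5 equiv), 5 Å MS, CH2Cl2/toluene, −20 °C, 3 added over 6 h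
Reagents that add atoms: none
Why: Proposed new method: the confined acid protonates the benzylic hydroxyl of 3, and water leaves with help from the 2-hydroxyl and 6-methoxy lone pairs to give methide 5, held by a hydrogen bond or ion pair to the chiral anion. The terminal carbon of 4 then bonds to the methide carbon while the carbonyl oxygen closes onto the developing benzylic cation, a concerted but asynchronous inverse-electron-demand hetero-Diels–Alder reaction forming C3–C4 and O1–C2. The closest known reaction type is the chiral Brønsted-acid-catalysed cycloaddition of in situ ortho-quinone methides bearing a substituent on the methide carbon with styrenes, together with the racemic thermal reaction of unsubstituted methides; enantiocontrol with an unsubstituted methide carbon is what is new. The pyran is closed by intermolecular [4π+2π] annulation without a tether, both ring bonds arising in the cycloaddition with the C–O bond lagging. C2 is set by the catalyst alone, whose pocket fixes the methide through the O–H···anion contact and exposes one enantiotopic face of the alkene. The 2-phenyl regiochemistry follows from polarity, the nucleophilic alkene terminus meeting the electrophilic methide carbon and the positive charge developing at the benzylic position. The step needs cycloaddition to beat Friedel–Crafts self-alkylation: the pivalate lowers the ring nucleophilicity of 3 and 6 and raises the electrophilicity of 5, and excess 4 with slow addition of 3 keeps the methide concentration low. Acylation of the 4-oxygen excludes a para-quinone methide, and only the 2-hydroxyl flanks the methide carbon, so a single heterodiene can form.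

Step 4
Reactants: 6 (2S)-5-methoxy-2-phenyl-3,4-dihydro-2H-chromen-7-yl 2,2-dimethylpropanoate
Product: 7 (2S)-5-methoxy-2-phenyl-3,4-dihydro-2H-chromen-7-ol
Conditions: K2CO3 (2 equiv), MeOH (degassed), 25 °C; aq NH4Cl
Reagents that add atoms: none
Why: Base-mediated methanolysis (transesterification) of the aryl ester; the ether-type C2 centre has no acidic hydrogen and cannot epimerise, and no hydrogenolysis is used next to the benzylic C2–O1 bond.

Step 5
Reactants: 7 (2S)-5-methoxy-2-phenyl-3,4-dihydro-2H-chromen-7-ol
Product: 8 (2S)-8-bromo-5-methoxy-2-phenyl-3,4-dihydro-2H-chromen-7-ol
Conditions: NBS (1.0 equiv), CH2Cl2, −78 °C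
Reagents that add atoms: N-bromosuccinimide, O=C1CCC(=O)N1Br
Why: Electrophilic aromatic bromination ortho to the phenol; C8 should be preferred because it is flanked only by the hydroxyl and the tied-back ring oxygen, whereas C6 is shielded by the 5-methoxy group, and one equivalent at low temperature limits dibromination.

Step 6
Reactants: 7 (2S)-5-methoxy-2-phenyl-3,4-dihydro-2H-chromen-7-ol
Product: 9 (2S)-8-[(dimethylamino)methyl]-5-methoxy-2-phenyl-3,4-dihydro-2H-chromen-7-ol
Conditions: CH2=NMe2+ I− (1.0 equiv), Et3N (1.1 equiv), CH2Cl2, 0 °C to rt
Reagents that add atoms: N,N-dimethylmethylideneammonium iodide, C=[N+](C)C.[I-]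
Why: Phenolic Mannich reaction with a preformed iminium salt; ortho-aminomethylation should go to the less hindered C8 for the same steric reason as in step 5, and the absence of free formaldehyde avoids methylene-bridged homodimers.

Step 7
Reactants: 9 (2S)-8-[(dimethylamino)methyl]-5-methoxy-2-phenyl-3,4-dihydro-2H-chromen-7-ol; 8 (2S)-8-bromo-5-methoxy-2-phenyl-3,4-dihydro-2H-chromen-7-ol
Product: 11 (2S)-8-{[(2S)-8-bromo-7-hydroxy-5-methoxy-2-phenyl-3,4-dihydro-2H-chromen-6-yl]methyl}-5-methoxy-2-phenyl-3,4-dihydro-2H-chromen-7-ol, via ortho-quinone methide 10 (not isolated)
Conditions: 8 (2 equiv), toluene, 110 °C, argon sweep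
Reagents that add atoms: none
Why: Thermal retro-Mannich loss of dimethylamine from the phenolic Mannich base gives methide 10, which is captured by ortho C-alkylation of phenol 8 (Friedel–Crafts-type conjugate addition); bromine at C8 leaves C6 as the only ring position of 8 that can react, and neither stereocentre is involved.

Step 8
Reactants: 11 (2S)-8-{[(2S)-8-bromo-7-hydroxy-5-methoxy-2-phenyl-3,4-dihydro-2H-chromen-6-yl]methyl}-5-methoxy-2-phenyl-3,4-dihydro-2H-chromen-7-ol
Product: 12 (2S)-8-{[(2S)-7-hydroxy-5-methoxy-2-phenyl-3,4-dihydro-2H-chromen-6-yl]methyl}-5-methoxy-2-phenyl-3,4-dihydro-2H-chromen-7-ol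
Conditions: H2 (1 atm), 10% Pd/C, Et3N (3 equiv), EtOAc/MeOH, rt
Reagents that add atoms: none
Why: Catalytic hydrodehalogenation of the aryl bromide; aryl C–Br cleavage is fast under these conditions, and the amine both traps HBr and suppresses hydrogenolysis of the benzylic C2–O1 ethers, so both stereocentres should be retained.

## Compound list

1 | 2,4-dihydroxy-6-methoxybenzaldehyde | COc1cc(O)cc(O)c1C=O | starting material
2 | 4-formyl-3-hydroxy-5-methoxyphenyl 2,2-dimethylpropanoate | COc1cc(OC(=O)C(C)(C)C)cc(O)c1C=O | intermediate
3 | 3-hydroxy-4-(hydroxymethyl)-5-methoxyphenyl 2,2-dimethylpropanoate | COc1cc(OC(=O)C(C)(C)C)cc(O)c1CO | intermediate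
4 | styrene | C=Cc1ccccc1 | starting material
5 | 5-methoxy-4-methylidene-3-oxocyclohexa-1,5-dien-1-yl 2,2-dimethylpropanoate (ortho-quinone methide) | COC1=CC(OC(=O)C(C)(C)C)=CC(=O)C1=C | intermediate (not isolated)
6 | (2S)-5-methoxy-2-phenyl-3,4-dihydro-2H-chromen-7-yl 2,2-dimethylpropanoate | COc1cc(OC(=O)C(C)(C)C)cc2c1CC[C@@H](c1ccccc1)O2 | intermediate
7 | (2S)-5-methoxy-2-phenyl-3,4-dihydro-2H-chromen-7-ol | COc1cc(O)cc2c1CC[C@@H](c1ccccc1)O2 | intermediate
8 | (2S)-8-bromo-5-methoxy-2-phenyl-3,4-dihydro-2H-chromen-7-ol | COc1cc(O)c(Br)c2c1CC[C@@H](c1ccccc1)O2 | intermediate
9 | (2S)-8-[(dimethylamino)methyl]-5-methoxy-2-phenyl-3,4-dihydro-2H-chromen-7-ol | COc1cc(O)c(CN(C)C)c2c1CC[C@@H](c1ccccc1)O2 | intermediate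
10 | (2S)-5-methoxy-8-methylidene-2-phenyl-3,4-dihydro-2H-chromen-7(8H)-one (ortho-quinone methide) | COC1=CC(=O)C(=C)C2=C1CC[C@@H](c1ccccc1)O2 | intermediate (not isolated)
11 | (2S)-8-{[(2S)-8-bromo-7-hydroxy-5-methoxy-2-phenyl-3,4-dihydro-2H-chromen-6-yl]methyl}-5-methoxy-2-phenyl-3,4-dihydro-2H-chromen-7-ol | COc1cc(O)c(Cc2c(O)c(Br)c3c(c2OC)CC[C@@H](c2ccccc2)O3)c2c1CC[C@@H](c1ccccc1)O2 | intermediate
12 | (2S)-8-{[(2S)-7-hydroxy-5-methoxy-2-phenyl-3,4-dihydro-2H-chromen-6-yl]methyl}-5-methoxy-2-phenyl-3,4-dihydro-2H-chromen-7-ol | COc1cc(O)c(Cc2c(O)cc3c(c2OC)CC[C@@H](c2ccccc2)O3)c2c1CC[C@@H](c1ccccc1)O2 | target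

## Step count and least certain steps

Total step count: 8 steps. Longest linear sequence: 7 steps (1, 2, 3, 4, 5 or 6, 7, 8).

Step 3 (key step, Proposed new method). Three things are most likely to go wrong. Arylation of the methide by the electron-rich rings of 3 and 6 may outrun cycloaddition, because styrene is a weak nucleophile. Facial discrimination may be poor, because the methide carbon carries no substituent to orient it in the catalyst pocket. The strong acid may start oligomerisation of styrene.
Fallback (known chemistry, from 2, returning at 6):
- Wittig olefination of 2 with 1-phenyl-2-(triphenylphosphoranylidene)ethanone in toluene at 80 °C should give 3-hydroxy-5-methoxy-4-[(1E)-3-oxo-3-phenylprop-1-en-1-yl]phenyl 2,2-dimethylpropanoate F1.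
- Hydrogenation of the alkene (H2, Pd/C, EtOAc, stopped after one equivalent) should give 3-hydroxy-5-methoxy-4-(3-oxo-3-phenylpropyl)phenyl 2,2-dimethylpropanoate F2.
- Noyori transfer hydrogenation with RuCl(p-cymene)[(R,R)-TsDPEN] in HCO2H/Et3N should give 3-hydroxy-4-[(3R)-3-hydroxy-3-phenylpropyl]-5-methoxyphenyl 2,2-dimethylpropanoate F3.
- Intramolecular Mitsunobu etherification (PPh3, DIAD, THF, 0 °C) should close the pyran with inversion to give 6 with the (2S) configuration.

Step 7. The methide may be consumed by the free C6 position of its own precursor 9 or of unit A in the product, because the brominated phenol 8 is the less reactive nucleophile; oligomers would result.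
Fallback (roles of the halves reversed, from 8, returning at 11): Mannich reaction of 8 with the same iminium salt at its only free position should give (2S)-8-bromo-6-[(dimethylamino)methyl]-5-methoxy-2-phenyl-3,4-dihydro-2H-chromen-7-ol F6. Heating F6 in toluene with an excess of 7 should release (2S)-8-bromo-5-methoxy-6-methylidene-2-phenyl-3,4-dihydro-2H-chromen-7(6H)-one F7. F7 has no open ring position for self-condensation and should be captured by 7 at C8 to give 11.

Step 5. Site selectivity between C6 and C8 may be poor and a second bromination may occur, because the free phenol activates both ortho positions strongly.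
Fallback (bromination before unmasking, from 6, returning at 8): treatment of 6 with NBS in MeCN at 0 °C should brominate the less activated ester once, at the less hindered C8, to give (2S)-8-bromo-5-methoxy-2-phenyl-3,4-dihydro-2H-chromen-7-yl 2,2-dimethylpropanoate F4. Methanolysis with K2CO3 in MeOH should then give 8.

Step 6. Aminomethylation may be partly diverted to C6 or go twice, for the same reason as in step 5.
Fallback (C8 carbon introduced through the bromide, from 8, returning at 9): treatment of 8 with n-BuLi (2.2 equiv) in THF at −78 °C should deprotonate the phenol and exchange bromine to give lithium (2S)-8-lithio-5-methoxy-2-phenyl-3,4-dihydro-2H-chromen-7-olate F5. Its aryllithium carbon should add to N,N-dimethylmethylideneammonium iodide to give 9 on aqueous work-up. The C8 position of both halves would then rest on the single bromination.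

Step 8. Hydrogenolytic opening of the benzylic C2–O1 bonds may compete, or reduction of the hindered, electron-rich bromide may be slow.
Fallback (radical chain reduction in place of hydrogenolysis, from 11, returning at 12): (Me3Si)3SiH with AIBN in toluene at 80 °C should replace bromine by hydrogen without touching benzylic ethers. No new compound is involved.

## Further compounds

F1 | step 3 | 3-hydroxy-5-methoxy-4-[(1E)-3-oxo-3-phenylprop-1-en-1-yl]phenyl 2,2-dimethylpropanoate | COc1cc(OC(=O)C(C)(C)C)cc(O)c1/C=C/C(=O)c1ccccc1
F2 | step 3 | 3-hydroxy-5-methoxy-4-(3-oxo-3-phenylpropyl)phenyl 2,2-dimethylpropanoate | COc1cc(OC(=O)C(C)(C)C)cc(O)c1CCC(=O)c1ccccc1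
F3 | step 3 | 3-hydroxy-4-[(3R)-3-hydroxy-3-phenylpropyl]-5-methoxyphenyl 2,2-dimethylpropanoate | COc1cc(OC(=O)C(C)(C)C)cc(O)c1CC[C@@H](O)c1ccccc1
F4 | step 5 | (2S)-8-bromo-5-methoxy-2-phenyl-3,4-dihydro-2H-chromen-7-yl 2,2-dimethylpropanoate | COc1cc(OC(=O)C(C)(C)C)c(Br)c2c1CC[C@@H](c1ccccc1)O2
F5 | step 6 | lithium (2S)-8-lithio-5-methoxy-2-phenyl-3,4-dihydro-2H-chromen-7-olate | COc1cc(O[Li])c([Li])c2c1CC[C@@H](c1ccccc1)O2
F6 | step 7 | (2S)-8-bromo-6-[(dimethylamino)methyl]-5-methoxy-2-phenyl-3,4-dihydro-2H-chromen-7-ol | COc1c(CN(C)C)c(O)c(Br)c2c1CC[C@@H](c1ccccc1)O2
F7 | step 7 | (2S)-8-bromo-5-methoxy-6-methylidene-2-phenyl-3,4-dihydro-2H-chromen-7(6H)-one | COC1=C2CC[C@@H](c3ccccc3)OC2=C(Br)C(=O)C1=C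
F0 | step 8 | none | none
A1 | alternative 1 | (2S)-8-{[(2S)-7-(tert-butyldimethylsilyloxy)-5-methoxy-2-phenyl-3,4-dihydro-2H-chromen-6-yl]methyl}-5-methoxy-2-phenyl-3,4-dihydro-2H-chromen-7-ol | COc1cc(O)c(Cc2c(O[Si](C)(C)C(C)(C)C)cc3c(c2OC)CC[C@@H](c2ccccc2)O3)c2c1CC[C@@H](c1ccccc1)O2
A2 | alternative 1 | 2-[(3S)-3-({3-[(2S)-7-(tert-butyldimethylsilyloxy)-5-methoxy-2-phenyl-3,4-dihydro-2H-chromen-6-yl]prop-1-yn-1-yl}oxy)-3-phenylpropyl]-3-methoxycyclobut-2-en-1-one | COC1=C(CC[C@@H](c2ccccc2)OC#CCc2c(O[Si](C)(C)C(C)(C)C)cc3c(c2OC)CC[C@@H](c2ccccc2)O3)C(=O)C1
A3 | alternative 2 | (2S,2'S)-8,6'-methylenebis[7-(tert-butyldimethylsilyloxy)-5-methoxy-2-phenyl-2H-chromene] | COc1cc(O[Si](C)(C)C(C)(C)C)c(Cc2c(O[Si](C)(C)C(C)(C)C)cc3c(c2OC)C=C[C@@H](c2ccccc2)O3)c2c1C=C[C@@H](c1ccccc1)O2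
A4 | alternative 2 | 8,6'-methylenebis[7-(tert-butyldimethylsilyloxy)-2-ethoxy-5-methoxy-2H-chromene] (mixture of acetal stereoisomers) | COc1cc(O[Si](C)(C)C(C)(C)C)c(Cc2c(O[Si](C)(C)C(C)(C)C)cc3c(c2OC)C=CC(OCC)O3)c2c1C=CC(OCC)O2
A5 | alternative 2 | phenylboronic acid | OB(O)c1ccccc1
A6 | alternative 3 | (2S)-8-{[(2S)-7-(benzyloxy)-5-methoxy-2-phenyl-3,4-dihydro-2H-chromen-6-yl]methyl}-5-methoxy-2-phenyl-3,4-dihydro-2H-chromen-7-ol | COc1cc(O)c(Cc2c(OCc3ccccc3)cc3c(c2OC)CC[C@@H](c2ccccc2)O3)c2c1CC[C@@H](c1ccccc1)O2
A7 | alternative 3 | 2-{[(2S)-7-(benzyloxy)-5-methoxy-2-phenyl-3,4-dihydro-2H-chromen-6-yl]methyl}-3-{[(1S)-3-iodo-1-phenylpropyl]oxy}-5-methoxyphenol | COc1cc(O)c(Cc2c(OCc3ccccc3)cc3c(c2OC)CC[C@@H](c2ccccc2)O3)c(O[C@@H](CCI)c2ccccc2)c1
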